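All four outer-ring oxygens are disconnected at once. In each outer ring the butyryl-bearing carbon C1 lies between the hydroxylated carbons C2 and C6, so a directing group made from that ketone reaches every oxygenation site, and these four positions are the only aromatic C–H bonds once the fully substituted central ring is in place. One palladium-catalysed operation turns the four C–H bonds into aryl acetates. Its substrate is 3,5-dibenzylated 2,4,6-triacetoxyacetophenone whose two 4-methoxy-3-methylphenyl arms carry their butyryl groups as E O-methyl oximes; it comes from double Friedel–Crafts benzylation of 2,4,6-trihydroxyacetophenone. Oxime cleavage and deacetylation finish the synthesis.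

Key step: step 5

Remark on geometry: both oxime ethers are drawn and named as E isomers (methoxy anti to the aryl ring, nitrogen lone pair toward the ring); this is the thermodynamically favoured geometry and it is erased when the oximes are cleaved.

Remark on the structures: the substrate and the product of the key step map atom for atom onto the target and need no correction. The one change of design is that the oxime ethers are made before the phenols are acetylated, because methoxyamine would otherwise attack aryl acetates.

Remark on numbering: in the outer rings C1 carries the butyryl (or oxime) carbon, C2 and C6 the oxygens, C3 the methyl group, C4 the methoxy group and C5 the methylene bridge.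

Remark on handling: the chloromethylation in step 2 can form traces of bis(chloromethyl) ether and is run in a closed, scrubbed apparatus.

Step 1
Reactants: 1 2-methylanisole; 2 butanoyl chloride
Product: 3 1-(4-methoxy-3-methylphenyl)butan-1-one
Conditions: AlCl3 (1.1 equiv), CH2Cl2, 0 °C → rt; aq. HCl quench
Reagents that add atoms: none
Why: Friedel–Crafts acylation should go para to the methoxy group, the stronger director, giving the 4-methoxy-3-methylphenyl ketone as with other acyl chlorides on this arene.

Step 2
Reactants: 3 1-(4-methoxy-3-methylphenyl)butan-1-one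
Product: 4 1-[3-(chloromethyl)-4-methoxy-5-methylphenyl]butan-1-one
Conditions: (CH2O)n, conc. HCl, ZnCl2 (cat.), AcOH, 55 °C
Reagents that add atoms: paraformaldehyde (formaldehyde unit), C=O; hydrogen chloride, Cl
Why: Blanc chloromethylation should enter C5, the only position that is ortho to the methoxy group and meta to the ketone, as in the chloromethylation of other 4-alkoxyaryl ketones.

Step 3
Reactants: 4 1-[3-(chloromethyl)-4-methoxy-5-methylphenyl]butan-1-one (2.2 equiv); 5 2,4,6-trihydroxyacetophenone (dried)
Product: 6 3,5-bis(5-butanoyl-2-methoxy-3-methylbenzyl)-2,4,6-trihydroxyacetophenone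
Conditions: ZnCl2 (anhydrous, 1 equiv), 1,4-dioxane, 80 °C
Reagents that add atoms: none
Why: Friedel–Crafts benzylation: ZnCl2 activates the benzylic chloride and the two free ring carbons of the phloroglucinol, the most nucleophilic sites present, should each be alkylated once because attack at carbon is followed by rearomatisation and the deactivated arm rings cannot compete.

Step 4
Reactants: 6 3,5-bis(5-butanoyl-2-methoxy-3-methylbenzyl)-2,4,6-trihydroxyacetophenone
Product: 8 2-acetyl-4,6-bis{5-[(1E)-N-methoxybutanimidoyl]-2-methoxy-3-methylbenzyl}benzene-1,3,5-triyl triacetate, via triol bis(O-methyl oxime) 7 (not isolated)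
Conditions: MeONH2·HCl (2.3 equiv), pyridine, rt; then Ac2O, DMAP (cat.), rt → 40 °C
Reagents that add atoms: methoxyamine hydrochloride, CON.Cl; acetic anhydride, CC(=O)OC(C)=O
Why: Oxime ether condensation followed by O-acetylation: methoxyamine should take the two unhindered butyrophenone carbonyls (E isomer favoured thermodynamically) and spare the central acetyl group, which is flanked by two hydroxyls and deactivated as a vinylogous acid that is largely ionised in pyridine, and Ac2O/DMAP then esterifies the three phenols and destroys surplus methoxyamine.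

Step 5
Reactants: 8 2-acetyl-4,6-bis{5-[(1E)-N-methoxybutanimidoyl]-2-methoxy-3-methylbenzyl}benzene-1,3,5-triyl triacetate
Product: 9 2-acetyl-4,6-bis{2,4-diacetoxy-3-[(1E)-N-methoxybutanimidoyl]-6-methoxy-5-methylbenzyl}benzene-1,3,5-triyl triacetate
Conditions: Pd(OAc)2 (20 mol %), PhI(OAc)2 (6 equiv, in portions), AcOH/Ac2O 1:1, 100 °C
Reagents that add atoms: (diacetoxyiodo)benzene, CC(=O)OI(OC(C)=O)c1ccccc1
Why: Proposed new method: the E oxime nitrogen binds Pd(OAc)2 and acetate-assisted concerted metalation–deprotonation of the neighbouring ring C–H gives a five-membered palladacycle, which PhI(OAc)2 oxidises to a tetravalent palladium acetate that forms the aryl C–O bond by reductive elimination and returns divalent palladium; rotation about the aryl–C(=N) bond then presents the second ortho C–H, and the cycle runs four times in all. The closest known reaction type is the Pd(OAc)2/PhI(OAc)2 ortho-acetoxylation of aryl ketone O-methyl oximes, which also gives 2,6-diacetoxy products; what is new is that every C–H here lies between the oxime-bearing carbon and a substituted carbon (C3 methyl or C5 methylene) and that four such events must be completed in one molecule. No ring is closed and no stereocentre is formed. Site selectivity is secured by the substrate: C2–H and C6–H of the two outer rings are the only aromatic C–H bonds, the central ring is fully substituted, directed attack on a CH2 bridge or a ring methyl group would need a seven-membered palladacycle, and the propyl chain is out of reach of an E oxime nitrogen. Chemoselectivity is helped by the electron-poor triacetoxy central ring, which disfavours oxidation of the benzylic bridges, by Ac2O as co-solvent, which keeps oxime ethers and acetates from hydrolysing, and by the release of each new oxygen as an acetate that resists further oxidation. Any Z oxime ether should equilibrate to the reactive E form in hot acetic acid.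

Step 6
Reactants: 9 2-acetyl-4,6-bis{2,4-diacetoxy-3-[(1E)-N-methoxybutanimidoyl]-6-methoxy-5-methylbenzyl}benzene-1,3,5-triyl triacetate
Product: 10 2-acetyl-4,6-bis(2,4-diacetoxy-3-butanoyl-6-methoxy-5-methylbenzyl)benzene-1,3,5-triyl triacetate
Conditions: TiCl3 (aq. HCl solution, 6 equiv), THF/H2O, rt → 50 °C
Reagents that add atoms: water, O
Why: Reductive deoximation: trivalent titanium cleaves the N–O bond and the N–H ketimine so formed, held out of conjugation by its two ortho acetoxy groups, should hydrolyse in the acidic medium, while any acetate lost at this stage is of no consequence because step 7 removes them all.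

Step 7
Reactants: 10 2-acetyl-4,6-bis(2,4-diacetoxy-3-butanoyl-6-methoxy-5-methylbenzyl)benzene-1,3,5-triyl triacetate
Product: 11 1-[3,5-bis(3-butanoyl-2,4-dihydroxy-6-methoxy-5-methylbenzyl)-2,4,6-trihydroxyphenyl]ethan-1-one (CNP0184345.0)
Conditions: K2CO3, MeOH (degassed), 0 °C → rt, Ar; then dilute HCl
Reagents that add atoms: none
Why: Base-promoted transesterification of aryl acetates with methanol is fast even at flanked positions and, run cold and free of oxygen, should leave the methylene bridges, methyl ethers and ketones untouched.

Compound list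

1 | 2-methylanisole (1-methoxy-2-methylbenzene) | COc1ccccc1C | starting material
2 | butanoyl chloride | CCCC(Cl)=O | starting material
3 | 1-(4-methoxy-3-methylphenyl)butan-1-one | CCCC(=O)c1ccc(OC)c(C)c1 | intermediate
4 | 1-[3-(chloromethyl)-4-methoxy-5-methylphenyl]butan-1-one | CCCC(=O)c1cc(C)c(OC)c(CCl)c1 | intermediate
5 | 2,4,6-trihydroxyacetophenone | CC(=O)c1c(O)cc(O)cc1O | starting material
6 | 3,5-bis(5-butanoyl-2-methoxy-3-methylbenzyl)-2,4,6-trihydroxyacetophenone | CC(=O)c1c(O)c(Cc2cc(C(=O)CCC)cc(C)c2OC)c(O)c(Cc2cc(C(=O)CCC)cc(C)c2OC)c1O | intermediate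
7 | 3,5-bis{5-[(1E)-N-methoxybutanimidoyl]-2-methoxy-3-methylbenzyl}-2,4,6-trihydroxyacetophenone | CC(=O)c1c(O)c(Cc2cc(/C(CCC)=N/OC)cc(C)c2OC)c(O)c(Cc2cc(/C(CCC)=N/OC)cc(C)c2OC)c1O | intermediate
8 | 2-acetyl-4,6-bis{5-[(1E)-N-methoxybutanimidoyl]-2-methoxy-3-methylbenzyl}benzene-1,3,5-triyl triacetate | CC(=O)c1c(OC(C)=O)c(Cc2cc(/C(CCC)=N/OC)cc(C)c2OC)c(OC(C)=O)c(Cc2cc(/C(CCC)=N/OC)cc(C)c2OC)c1OC(C)=O | intermediate
9 | 2-acetyl-4,6-bis{2,4-diacetoxy-3-[(1E)-N-methoxybutanimidoyl]-6-methoxy-5-methylbenzyl}benzene-1,3,5-triyl triacetate | CC(=O)c1c(OC(C)=O)c(Cc2c(OC(C)=O)c(/C(CCC)=N/OC)c(OC(C)=O)c(C)c2OC)c(OC(C)=O)c(Cc2c(OC(C)=O)c(/C(CCC)=N/OC)c(OC(C)=O)c(C)c2OC)c1OC(C)=O | intermediate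
10 | 2-acetyl-4,6-bis(2,4-diacetoxy-3-butanoyl-6-methoxy-5-methylbenzyl)benzene-1,3,5-triyl triacetate | CC(=O)c1c(OC(C)=O)c(Cc2c(OC(C)=O)c(C(=O)CCC)c(OC(C)=O)c(C)c2OC)c(OC(C)=O)c(Cc2c(OC(C)=O)c(C(=O)CCC)c(OC(C)=O)c(C)c2OC)c1OC(C)=O | intermediate
11 | 1-[3,5-bis(3-butanoyl-2,4-dihydroxy-6-methoxy-5-methylbenzyl)-2,4,6-trihydroxyphenyl]ethan-1-one | CCCC(=O)c1c(O)c(C)c(OC)c(Cc2c(O)c(Cc3c(O)c(C)c(OC)c(C(=O)CCC)c3O)c(O)c(C(C)=O)c2O)c1O | target

Total step count: 7. Longest linear sequence: 7 steps (1 → 11 through steps 1 to 7).

Steps most likely to fail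

Step 5. Palladation may stall at the doubly flanked positions, so that the sequence stops after one to three acetoxylations, or the oxidant may attack the benzylic bridges. The fallback uses known chemistry: the outer rings are brought in already oxygenated and the methylene bridges are formed last. It sets out from 5 and comes back at 11. Commercial 2,4,6-trihydroxytoluene (Cc1c(O)cc(O)cc1O) would be acylated with 2 (AlCl3, nitrobenzene/CH2Cl2, Friedel–Crafts) to 1-(2,4,6-trihydroxy-3-methylphenyl)butan-1-one F1. Selective methylation of the non-chelated hydroxyl para to the ketone (Me2SO4 1 equiv, K2CO3, acetone) should give 1-(2,6-dihydroxy-4-methoxy-3-methylphenyl)butan-1-one F2. A Mannich reaction at its single free ring position (aq. Me2NH, aq. formaldehyde, EtOH) should give 1-{3-[(dimethylamino)methyl]-2,6-dihydroxy-4-methoxy-5-methylphenyl}butan-1-one F3. Heating two equivalents of F3 with 5 in dioxane should expel dimethylamine, and the resulting ortho-quinone methide should be captured at the two free ring carbons of 5 to give 11.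

Step 3. The second benzylation may be incomplete, alkylation may occur on oxygen, or the hindered benzylic chloride may ionise too slowly. The fallback forms the two aryl–CH2 bonds by Negishi cross-coupling; it sets out from 5 and 4 and comes back at 6. Bromination of 5 (Br2, AcOH) should give 3,5-dibromo-2,4,6-trihydroxyacetophenone F4, and acetylation (Ac2O, pyridine) its triacetate 2-acetyl-4,6-dibromobenzene-1,3,5-triyl triacetate F5. Zinc dust and LiCl in THF should convert 4 into (5-butanoyl-2-methoxy-3-methylbenzyl)zinc chloride F6, a reagent class that tolerates ketones. Double coupling of F6 with F5 (Pd(OAc)2, SPhos, THF, rt → 50 °C) should give 2-acetyl-4,6-bis(5-butanoyl-2-methoxy-3-methylbenzyl)benzene-1,3,5-triyl triacetate F7, and cold K2CO3/MeOH should then return 6.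

Step 6. The N–O reduction may be slow or incomplete at the doubly ortho-substituted oxime ethers, leaving material with one oxime still in place. The fallback reverses the order of the endgame and replaces reduction by hydrolytic exchange; it sets out from 9 and comes back at 11. Methanolysis of 9 (K2CO3, MeOH, 0 °C, Ar) should give 3,5-bis{2,4-dihydroxy-3-[(1E)-N-methoxybutanimidoyl]-6-methoxy-5-methylbenzyl}-2,4,6-trihydroxyacetophenone F8. Acid-catalysed exchange with glyoxylic acid (aq. HCl, THF, 50 °C) should then pass the methoxyamine to the more electrophilic aldehyde and release 11.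

Further compounds

F1 | step 5 | 1-(2,4,6-trihydroxy-3-methylphenyl)butan-1-one | CCCC(=O)c1c(O)cc(O)c(C)c1O
F2 | step 5 | 1-(2,6-dihydroxy-4-methoxy-3-methylphenyl)butan-1-one | CCCC(=O)c1c(O)cc(OC)c(C)c1O
F3 | step 5 | 1-{3-[(dimethylamino)methyl]-2,6-dihydroxy-4-methoxy-5-methylphenyl}butan-1-one | CCCC(=O)c1c(O)c(CN(C)C)c(OC)c(C)c1O
F4 | step 3 | 3,5-dibromo-2,4,6-trihydroxyacetophenone | CC(=O)c1c(O)c(Br)c(O)c(Br)c1O
F5 | step 3 | 2-acetyl-4,6-dibromobenzene-1,3,5-triyl triacetate | CC(=O)c1c(OC(C)=O)c(Br)c(OC(C)=O)c(Br)c1OC(C)=O
F6 | step 3 | (5-butanoyl-2-methoxy-3-methylbenzyl)zinc chloride | CCCC(=O)c1cc(C)c(OC)c(C[Zn]Cl)c1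
F7 | step 3 | 2-acetyl-4,6-bis(5-butanoyl-2-methoxy-3-methylbenzyl)benzene-1,3,5-triyl triacetate | CC(=O)c1c(OC(C)=O)c(Cc2cc(C(=O)CCC)cc(C)c2OC)c(OC(C)=O)c(Cc2cc(C(=O)CCC)cc(C)c2OC)c1OC(C)=O
F8 | step 6 | 3,5-bis{2,4-dihydroxy-3-[(1E)-N-methoxybutanimidoyl]-6-methoxy-5-methylbenzyl}-2,4,6-trihydroxyacetophenone | CC(=O)c1c(O)c(Cc2c(O)c(/C(CCC)=N/OC)c(O)c(C)c2OC)c(O)c(Cc2c(O)c(/C(CCC)=N/OC)c(O)c(C)c2OC)c1O
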